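The flavanone is cut through ring C at O1–C8a and C4–C4a. Because ring A carries oxygen at C5 and C7, C4a and C8a are the two termini of a 3,5-dialkoxybenzyne, and the C5 oxygen next to C4a polarises that aryne so that an alkoxide bonds at C8a. One fluoride-triggered operation therefore joins the O1 alkoxide of an (S)-β-silyloxy ester to C8a and lets the C4a carbanion acylate on the ester, closing ring C with C2 untouched. The partners are a 3,5-bis(methoxymethoxy)-2-silylphenyl triflate and the trimethylsilyl ether of methyl (S)-3-hydroxy-3-(7-prenylbenzofuran-5-yl)propanoate.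

Key step: step 10

Remarks on the chemistry (assumptions and design choices):
- The bromohydroxyacetophenone, trimethylsilylacetylene, the prenylstannane and dimethyl carbonate used below are taken as commercial.
- The carbinol enters the annulation as its trimethylsilyl ether, so fluoride releases alkoxide and aryne together and the flask holds no O–H that could quench the aryl anion.
- The prenyl group is attached after both halogenations and the furan annulation, because electrophilic iodine would attack the alkene of an ortho-prenylphenol (iodoetherification).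
- The carbinol centre is set by reduction of a β-keto ester, whose facial sense is secure, so the benzofuran fragment is built from an acetophenone.

Step 1
Reactants: 1 phloroglucinol
Product: 2 3,5-bis(methoxymethoxy)phenol
Conditions: MOMCl (2.0 equiv), i-Pr2NEt (2.2 equiv), CH2Cl2/DMF, 0 °C to rt
Reagents that add atoms: chloromethyl methyl ether, COCCl
Why: Williamson-type O-alkylation of the phenol by the α-chloro ether (MOM protection); with two equivalents the bis-ether should be the main member of a statistical mixture and separable by chromatography from the mono- and tris-ethers, since each ether group lowers polarity stepwise.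

Step 2
Reactants: 2 3,5-bis(methoxymethoxy)phenol
Product: 3 2-bromo-3,5-bis(methoxymethoxy)phenol
Conditions: NBS (1.0 equiv), i-Pr2NH (10 mol%), CH2Cl2, −78 °C to 0 °C
Reagents that add atoms: N-bromosuccinimide, O=C1CCC(=O)N1Br
Why: Electrophilic aromatic bromination in its amine-catalysed ortho-selective form: the N-bromoamine made in situ is hydrogen-bonded to the phenol and should deliver bromine to one of the two equivalent positions between OH and an acetal oxygen in preference to C4, and NBS releases no strong acid that would endanger the acetals.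

Step 3
Reactants: 3 2-bromo-3,5-bis(methoxymethoxy)phenol
Product: 6 3,5-bis(methoxymethoxy)-2-(trimethylsilyl)phenyl trifluoromethanesulfonate, via aryl trimethylsilyl ether 4 (not isolated), via lithium silylphenoxide 5 (not isolated)
Conditions: HMDS, THF, 65 °C, then evaporation; n-BuLi, THF, −100 °C to −78 °C; Tf2O, −100 °C to rt
Reagents that add atoms: hexamethyldisilazane, C[Si](C)(C)N[Si](C)(C)C; trifluoromethanesulfonic anhydride, O=S(=O)(OS(=O)(=O)C(F)(F)F)C(F)(F)F
Why: O-silylation, bromine–lithium exchange and retro-Brook rearrangement (1,3 O-to-C silyl shift), then O-triflation of the freed phenoxide, is the standard entry to ortho-silylaryl triflates, and at −100 °C the exchange should outrun acetal-directed ring deprotonation.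

Step 4
Reactants: 7 1-(3-bromo-4-hydroxyphenyl)ethanone
Product: 8 1-(3-bromo-4-hydroxy-5-iodophenyl)ethanone
Conditions: NIS (1.05 equiv), TsOH·H2O (10 mol%), MeCN, rt
Reagents that add atoms: N-iodosuccinimide, O=C1CCC(=O)N1I
Why: Electrophilic aromatic iodination: the one free position ortho to the phenol is activated by OH, the para position is blocked, and the methyl ketone enolises too slowly at room temperature to compete.

Step 5
Reactants: 8 1-(3-bromo-4-hydroxy-5-iodophenyl)ethanone; 9 trimethylsilylacetylene (1.05 equiv)
Product: 12 1-(7-bromo-1-benzofuran-5-yl)ethanone, via silylethynylphenol 10 (not isolated), via 2-silylbenzofuran 11 (not isolated)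
Conditions: PdCl2(PPh3)2 (2 mol%), CuI (4 mol%), Et3N, THF, rt, then 60 °C; then TBAF·3H2O, THF, rt
Reagents that add atoms: none
Why: A known domino route from ortho-iodophenols to 2-unsubstituted benzofurans: Sonogashira coupling at C–I (C–Br is inert at room temperature and no alkyne is left on heating), copper-assisted 5-endo-dig attack of the phenoxide oxygen on the alkyne, and fluoride-mediated protodesilylation of C2 with water as proton source, in which fluoride is returned and silicon leaves as the silanol.

Step 6
Reactants: 12 1-(7-bromo-1-benzofuran-5-yl)ethanone; 13 tributyl(3-methylbut-2-en-1-yl)stannane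
Product: 14 1-[7-(3-methylbut-2-en-1-yl)-1-benzofuran-5-yl]ethanone
Conditions: Pd(PPh3)4 (5 mol%), DMF, 100 °C
Reagents that add atoms: none
Why: Migita–Kosugi–Stille coupling: oxidative addition of zerovalent palladium into the C–Br bond, allyl transfer from tin and reductive elimination at the less substituted allyl terminus should give the linear prenyl arene, the ketone and the furan being inert to these neutral conditions.

Step 7
Reactants: 14 1-[7-(3-methylbut-2-en-1-yl)-1-benzofuran-5-yl]ethanone; 15 dimethyl carbonate
Product: 16 methyl 3-[7-(3-methylbut-2-en-1-yl)-1-benzofuran-5-yl]-3-oxopropanoate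
Conditions: NaH (2.5 equiv), THF, 65 °C; then 1 M HCl, 0 °C
Reagents that add atoms: none
Why: Crossed Claisen condensation: the ketone enolate is C-acylated by the non-enolisable carbonate, and irreversible deprotonation of the β-keto ester by the second equivalent of hydride drives the equilibrium.

Step 8
Reactants: 16 methyl 3-[7-(3-methylbut-2-en-1-yl)-1-benzofuran-5-yl]-3-oxopropanoate
Product: 17 methyl (3S)-3-hydroxy-3-[7-(3-methylbut-2-en-1-yl)-1-benzofuran-5-yl]propanoate
Conditions: RuCl[(S,S)-TsDPEN](p-cymene) (1 mol%), HCO2H/Et3N (5:2), DMF, 40 °C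
Reagents that add atoms: none
Why: Noyori–Ikariya asymmetric transfer hydrogenation: the Ru–H/N–H pair delivers hydride and proton through an outer-sphere six-membered transition state in which a CH/π contact between the cymene ligand and the benzofuranyl group makes the (S,S)-ligand direct hydride to the Re face of the aryl ketone, setting the carbinol carbon as (S) (the sense by which acetophenone gives (S)-1-phenylethanol), while the isolated alkene and the furan are untouched by this hydride source.

Step 9
Reactants: 17 methyl (3S)-3-hydroxy-3-[7-(3-methylbut-2-en-1-yl)-1-benzofuran-5-yl]propanoate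
Product: 18 methyl (3S)-3-[7-(3-methylbut-2-en-1-yl)-1-benzofuran-5-yl]-3-[(trimethylsilyl)oxy]propanoate
Conditions: 1-(trimethylsilyl)imidazole (1.3 equiv), CH2Cl2, rt; hexane, filtration, evaporation
Reagents that add atoms: 1-(trimethylsilyl)imidazole, C[Si](C)(C)n1ccnc1
Why: O-silylation of the secondary alcohol by a neutral silyl-transfer reagent that releases only imidazole, so the ether can be isolated without aqueous work-up and the stereocentre is not involved.

Step 10
Reactants: 18 methyl (3S)-3-[7-(3-methylbut-2-en-1-yl)-1-benzofuran-5-yl]-3-[(trimethylsilyl)oxy]propanoate; 6 3,5-bis(methoxymethoxy)-2-(trimethylsilyl)phenyl trifluoromethanesulfonate (1.6 equiv)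
Product: 21 (2S)-5,7-bis(methoxymethoxy)-2-[7-(3-methylbut-2-en-1-yl)-1-benzofuran-5-yl]-2,3-dihydro-4H-chromen-4-one, via cesium alkoxide 19 (not isolated), via 3,5-bis(methoxymethoxy)benzyne 20 (not isolated)
Conditions: CsF (4 equiv), 18-crown-6 (4 equiv), THF, 0 °C to rt, 6 added over 2 h; pH 7 phosphate buffer, 0 °C
Reagents that add atoms: none
Why: Proposed new method: fluoride removes silicon from both partners, giving alkoxide 19 and, by 1,2-elimination of triflate, aryne 20; the alkoxide oxygen adds to the aryne carbon remote from the flanking acetal oxygen (the future C8a), and the carbanion left at the future C4a attacks the methyl ester and expels methoxide, which silicon takes up as MeOSiMe3. The closest known reaction types are the CsF-mediated annulation of arynes by methyl salicylates to xanthones and the O-arylation of alcohols by arynes; new here is a saturated secondary alkoxide that carries the ester two carbons away. Ring C closes by a 6-exo-trig acyl substitution, the ester C=O lying outside the forming ring. No stereocentre is created: C2 keeps the (S) configuration set in step 8 because its C–O bond is never broken. The step needs regioselectivity (oxygen at C8a, not C4a), secured by the inductive and distortion effect of the C5 alkoxy group of this 3-alkoxyaryne, and acylation in preference to protonation of the aryl anion, secured by the absence of any O–H (silyl ether as alkoxide source, aprotic THF) and by slow addition of 6, which keeps alkoxide ahead of aryne so that alkene and furan do not compete. The low temperature and the capture of methoxide on silicon should limit base-induced reopening of ring C to the chalcone, the one path that could erase C2.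

Step 11
Reactants: 21 (2S)-5,7-bis(methoxymethoxy)-2-[7-(3-methylbut-2-en-1-yl)-1-benzofuran-5-yl]-2,3-dihydro-4H-chromen-4-one
Product: 22 (2S)-5,7-dihydroxy-2-[7-(3-methylbut-2-en-1-yl)-1-benzofuran-5-yl]-2,3-dihydro-4H-chromen-4-one
Conditions: 3 M aq. HCl, MeOH, 45 °C
Reagents that add atoms: none
Why: Acid-catalysed solvolysis of the two mixed acetals through oxocarbenium ions (MOM deprotection); the C2–O1 bond and C2–H are inert to dilute acid because ring opening of a flavanone needs base, and the prenyl group has no neighbouring phenol to cyclise onto.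

Compound list
1 | phloroglucinol | Oc1cc(O)cc(O)c1 | starting material
2 | 3,5-bis(methoxymethoxy)phenol | Oc1cc(OCOC)cc(OCOC)c1 | intermediate
3 | 2-bromo-3,5-bis(methoxymethoxy)phenol | Oc1cc(OCOC)cc(OCOC)c1Br | intermediate
4 | [2-bromo-3,5-bis(methoxymethoxy)phenoxy]trimethylsilane (not isolated) | C[Si](C)(C)Oc1cc(OCOC)cc(OCOC)c1Br | intermediate
5 | lithium 3,5-bis(methoxymethoxy)-2-(trimethylsilyl)phenolate (not isolated) | [Li+].[O-]c1cc(OCOC)cc(OCOC)c1[Si](C)(C)C | intermediate
6 | 3,5-bis(methoxymethoxy)-2-(trimethylsilyl)phenyl trifluoromethanesulfonate | C[Si](C)(C)c1c(OCOC)cc(OCOC)cc1OS(=O)(=O)C(F)(F)F | intermediate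
7 | 1-(3-bromo-4-hydroxyphenyl)ethanone | CC(=O)c1ccc(O)c(Br)c1 | starting material
8 | 1-(3-bromo-4-hydroxy-5-iodophenyl)ethanone | CC(=O)c1cc(Br)c(O)c(I)c1 | intermediate
9 | trimethylsilylacetylene | C#C[Si](C)(C)C | starting material
10 | 1-{3-bromo-4-hydroxy-5-[(trimethylsilyl)ethynyl]phenyl}ethanone (not isolated) | CC(=O)c1cc(Br)c(O)c(C#C[Si](C)(C)C)c1 | intermediate
11 | 1-[7-bromo-2-(trimethylsilyl)-1-benzofuran-5-yl]ethanone (not isolated) | CC(=O)c1cc(Br)c2oc([Si](C)(C)C)cc2c1 | intermediate
12 | 1-(7-bromo-1-benzofuran-5-yl)ethanone | CC(=O)c1cc(Br)c2occc2c1 | intermediate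
13 | tributyl(3-methylbut-2-en-1-yl)stannane | CCCC[Sn](CCCC)(CCCC)CC=C(C)C | starting material
14 | 1-[7-(3-methylbut-2-en-1-yl)-1-benzofuran-5-yl]ethanone | CC(=O)c1cc(CC=C(C)C)c2occc2c1 | intermediate
15 | dimethyl carbonate | COC(=O)OC | starting material
16 | methyl 3-[7-(3-methylbut-2-en-1-yl)-1-benzofuran-5-yl]-3-oxopropanoate | COC(=O)CC(=O)c1cc(CC=C(C)C)c2occc2c1 | intermediate
17 | methyl (3S)-3-hydroxy-3-[7-(3-methylbut-2-en-1-yl)-1-benzofuran-5-yl]propanoate | CC(C)=CCc1cc([C@@H](O)CC(=O)OC)cc2ccoc12 | intermediate
18 | methyl (3S)-3-[7-(3-methylbut-2-en-1-yl)-1-benzofuran-5-yl]-3-[(trimethylsilyl)oxy]propanoate | CC(C)=CCc1cc([C@@H](O[Si](C)(C)C)CC(=O)OC)cc2ccoc12 | intermediate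
19 | cesium (1S)-3-methoxy-1-[7-(3-methylbut-2-en-1-yl)-1-benzofuran-5-yl]-3-oxopropan-1-olate (not isolated) | CC(C)=CCc1cc([C@@H]([O-])CC(=O)OC)cc2ccoc12.[Cs+] | intermediate
20 | 3,5-bis(methoxymethoxy)benzyne (not isolated) | COCOC1=CC(OCOC)=CC#C1 | intermediate
21 | (2S)-5,7-bis(methoxymethoxy)-2-[7-(3-methylbut-2-en-1-yl)-1-benzofuran-5-yl]-2,3-dihydro-4H-chromen-4-one | CC(C)=CCc1cc([C@@H]2CC(=O)c3c(OCOC)cc(OCOC)cc3O2)cc2ccoc12 | intermediate
22 | (2S)-5,7-dihydroxy-2-[7-(3-methylbut-2-en-1-yl)-1-benzofuran-5-yl]-2,3-dihydro-4H-chromen-4-one | CC(C)=CCc1cc([C@@H]2CC(=O)c3c(O)cc(O)cc3O2)cc2ccoc12 | target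

Total step count: 11 (steps 1–3 to the aryne precursor, steps 4–9 to the silyloxy ester, steps 10–11 to the target).
Longest linear sequence: 8 steps (7 to 22 through steps 4, 5, 6, 7, 8, 9, 10 and 11).

Steps most likely to fail

1. Step 10 (proposed new method). The aryl anion may be protonated before it acylates, either by the α-methylene of its own ester or by traces of water. That would give the open aryl ether and then β-elimination. Ring C, once formed, may also reopen in the basic medium with loss of configuration at C2. The fallback uses known chemistry, sets out from 16 and 3, and returns at 21.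
   - Compound 16 would be reduced with the enantiomeric catalyst RuCl[(R,R)-TsDPEN](p-cymene) in HCO2H/Et3N to methyl (3R)-3-hydroxy-3-[7-(3-methylbut-2-en-1-yl)-1-benzofuran-5-yl]propanoate F1.
   - Aminolysis with MeNHOMe·HCl and i-PrMgCl (THF, −15 °C) would give the Weinreb amide (3R)-3-hydroxy-N-methoxy-N-methyl-3-[7-(3-methylbut-2-en-1-yl)-1-benzofuran-5-yl]propanamide F2.
   - Bromophenol 3 would be converted with n-BuLi (2 equiv, THF, −78 °C) into lithium 2-lithio-3,5-bis(methoxymethoxy)phenolate F3. Added in excess to F2, whose hydroxyl is first deprotonated with i-PrMgCl, it should give (3R)-3-hydroxy-1-[2-hydroxy-4,6-bis(methoxymethoxy)phenyl]-3-[7-(3-methylbut-2-en-1-yl)-1-benzofuran-5-yl]propan-1-one F4.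
   - Intramolecular Mitsunobu etherification (PPh3, DIAD, THF, 0 °C) would close ring C with inversion at the carbinol carbon and deliver 21 in the (S) configuration.

2. Step 2. Site selectivity may be poor, with attack at C4 between the two acetal oxygens or double bromination. The fallback replaces halogenation by directed ortho metalation, sets out from 2 and returns at 6.
   - Phenol 2 and isopropyl isocyanate (Et3N cat., CH2Cl2) would give 3,5-bis(methoxymethoxy)phenyl N-isopropylcarbamate F5.
   - N-silylation in situ (TMSOTf, TMEDA), lithiation with n-BuLi/TMEDA (Et2O, −78 °C) and a TMSCl quench with mild aqueous work-up should give 3,5-bis(methoxymethoxy)-2-(trimethylsilyl)phenyl N-isopropylcarbamate F6. Lithiation is expected at the position flanked by the carbamate, the stronger director, and an acetal oxygen.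
   - Carbamate cleavage with Et2NH and DBU (MeCN, 40 °C) would free 3,5-bis(methoxymethoxy)-2-(trimethylsilyl)phenol F7, which would be triflated in the same flask with PhNTf2 to give 6.

3. Step 6. Regiocontrol in the allyl transfer may be lost (coupling at the γ-terminus to the 1,1-dimethylallyl isomer), or the double bond may migrate into conjugation. The fallback builds the prenyl group in two C–C events, sets out from 12 and returns at 14.
   - Stille coupling of 12 with allyltributylstannane (Pd(PPh3)4, DMF, 90 °C), in which both allyl termini are the same, would give 1-[7-(prop-2-en-1-yl)-1-benzofuran-5-yl]ethanone F8.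
   - Olefin cross-metathesis with excess 2-methyl-2-butene (second-generation Grubbs catalyst, CH2Cl2, 40 °C) would convert F8 into 14.

Further compounds
F1 | step 10 | methyl (3R)-3-hydroxy-3-[7-(3-methylbut-2-en-1-yl)-1-benzofuran-5-yl]propanoate | CC(C)=CCc1cc([C@H](O)CC(=O)OC)cc2ccoc12
F2 | step 10 | (3R)-3-hydroxy-N-methoxy-N-methyl-3-[7-(3-methylbut-2-en-1-yl)-1-benzofuran-5-yl]propanamide | CC(C)=CCc1cc([C@H](O)CC(=O)N(C)OC)cc2ccoc12
F3 | step 10 | lithium 2-lithio-3,5-bis(methoxymethoxy)phenolate | [Li+].[O-]c1cc(OCOC)cc(OCOC)c1[Li]
F4 | step 10 | (3R)-3-hydroxy-1-[2-hydroxy-4,6-bis(methoxymethoxy)phenyl]-3-[7-(3-methylbut-2-en-1-yl)-1-benzofuran-5-yl]propan-1-one | CC(C)=CCc1cc([C@H](O)CC(=O)c3c(O)cc(OCOC)cc3OCOC)cc2ccoc12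
F5 | step 2 | 3,5-bis(methoxymethoxy)phenyl N-isopropylcarbamate | CC(C)NC(=O)Oc1cc(OCOC)cc(OCOC)c1
F6 | step 2 | 3,5-bis(methoxymethoxy)-2-(trimethylsilyl)phenyl N-isopropylcarbamate | CC(C)NC(=O)Oc1cc(OCOC)cc(OCOC)c1[Si](C)(C)C
F7 | step 2 | 3,5-bis(methoxymethoxy)-2-(trimethylsilyl)phenol | Oc1cc(OCOC)cc(OCOC)c1[Si](C)(C)C
F8 | step 6 | 1-[7-(prop-2-en-1-yl)-1-benzofuran-5-yl]ethanone | CC(=O)c1cc(CC=C)c2occc2c1
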